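## Structural features

The target is a trans-fused decalin. Ring A (C1–C5, C10) carries a ketone at C3 and a 2-carboxyethyl chain at C4. Ring B (C5–C10) carries methyl groups at C5, C8 and C9, and C9 is joined through the C11 methylene to a 2,5-dihydroxy-3-methylphenyl (hydroquinone) ring. Four stereocentres are contiguous around ring B (C8, C9, C10, C5); two of them are quaternary (C9, C5) and are separated only by C10. The fifth, C4, lies between the quaternary C5 and the C3 carbonyl. The C5 and C9 methyl groups are syn-diaxial, and the C8 methyl is cis to the C9 arylmethyl group, hence axial in the trans-decalin. Fragile groups are the hydroquinone (air oxidation to the quinone), the δ-keto acid and the enolisable C4, whose target configuration (chain equatorial) is nevertheless the thermodynamic one. The real difficulty is the C8–C9–C10–C5 array, with two quaternary carbons and an axial C8 methyl that cannot be left to equilibration, together with regiocontrol at C4 against C2. The key step exploits the fact that C10 (H trans to the C5 methyl) and quaternary C5 are neighbours on ring B and hold the two arms of ring A, C1 and C4, trans to each other. That is the pattern left by conjugate addition to a C5=C10 enone with its carbonyl at C6, followed by alkylation of the enolate.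

## Logic of the disconnections

36 ⇒ 35. The two aryl O–CH3 bonds are the last to be cleaved in the forward sense. A free hydroquinone would be oxidised or deprotonated in almost every earlier operation, whereas methyl ethers are inert to organometallic reagents, strong bases, oxidants and acid. The gain is that the one oxidation-sensitive group exists only in the final compound. The demand is a dealkylation that leaves the C3 ketone, the acid and C4 untouched.

35 ⇒ 33 (through 34). A carboxyl group is added retrosynthetically to C4 and both acids are masked as tert-butyl esters. The reason is regiochemistry: with an ester on C4, that carbon and not C2 is the acidic position of ring A. The price is one carbon that is lost again. The forward step must cleave two tert-butyl esters, decarboxylate, and protonate C4 so that the chain ends equatorial.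

33 ⇒ 31 + 32. The bond between C4 and the first chain carbon is cut (Michael retron). This removes the whole acid chain as a commodity acrylate. The forward step has to form a bond at a carbon that becomes quaternary next to the quaternary C5.

31 ⇒ 30. The C3–C4 bond of ring A is cut (Dieckmann retron), which opens the decalin to a monocyclic ring B with two ester arms. A Claisen-type closure is preferred to an aldol between a C4 ester and a C3 aldehyde, because there the aldehyde, not the ester, would be enolised first. The condensation also delivers C3 and C4 in the oxidation states needed for the next step. The demand is that only the C4 enolate acts as nucleophile and only the C3 ester as electrophile, which is why C4 carries a tert-butyl ester and C3 a methyl ester.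

30 ⇒ 28 (through 29). No skeletal bond is cut. C3 is taken back from the ester to the aldehyde and then to the acetal, the form in which the C1–C3 arm tolerates organometallic reagents. The forward steps must hydrolyse the acetal and oxidise the aldehyde without loss of the tert-butyl ester.

28 ⇒ 24 (through 27 and 26). The C6 carbonyl is reinstated. It has no counterpart in 36 but is the activating group of the key step. Its forward removal must work on a ketone flanked by a quaternary carbon and must avoid hydrazine and hydride reagents, which would cyclise onto the ester three atoms away. An enol triflate that is reduced and then hydrogenated meets this.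

24 ⇒ 19 + 20 + 21 (through 23 and 22). The bonds C10–C1 and C5–C4 are cut in one operation; this is the key disconnection. It removes both arms of ring A and the C10 and C5 stereocentres, and leaves a monocyclic enone whose only stereocentres are C8 and C9. The forward step must add at C10 from the α face, alkylate C5 trans to the new arm, and give 1,4- over 1,2-addition and C- over O-alkylation.

19 ⇒ 15 (through 18, 17 and 16). The enone is transposed: C6=O with C5=C10 is traced back to C10=O with C5=C6. The reason is that a carbonyl at C10 is what allows C8 and C9 to be set by conjugate addition and trapping. The demand is a 1,3-carbonyl transposition at a hindered ketone that leaves C8 and C9 alone.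

15 ⇒ 11 (through 14, 13 and 12). The C5 methyl group and the C5=C6 unsaturation are removed. Because C9 is quaternary, 11 can be enolised only toward C5, so both forward operations are regiochemically unambiguous.

11 ⇒ 9 (through 10). The C8–CH3 and C9–CH3 bonds are cut. Conjugate addition of methyl sets C8 under catalyst control, and the enolate so formed takes the second methyl anti to the first. With the arylmethyl group already on C9, this order of introduction is what places it cis to the C8 methyl. The gain is an achiral precursor. The demand is high enantioselectivity on an α-substituted enone.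

9 ⇒ 7 ⇒ 6 ⇒ 3 + 4 (through 8 and 5). The C9–C11 bond is cut between an aromatic aldehyde and a cyclic 1,3-dione; the two ring carbonyls are then told apart by way of 7. The forward steps must give C- and not O-alkylation of 4 (hence a reductive alkylation) and must reduce only one carbonyl.

3 ⇒ 2 ⇒ 1. The aryl–CHO bond and one O–CH3 bond are cut. In 1 the only free position ortho to the hydroxyl is the one required, so the formylation is regiochemically fixed.

## Other disconnections considered

Alternative 1: The cut removes C8–C9 and C5–C10 together, so that ring B is the cycloadduct and ring A the tether ring of an intramolecular Diels–Alder reaction. The arylmethyl group is reduced to a C11 aldehyde, which also activates the dienophile.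
- Forward step: trienal A1, an E-2-methyl enal linked through C1–C4 to an E,E-diene, would be heated or treated with Me2AlCl to give octalin aldehyde A2.
- In favour: both rings and the C5, C8, C9 and C10 centres would arise in one concerted, suprafacial step. The relative configuration follows in part from alkene geometry: the E-enal puts the formyl group trans to C1, and the two outward diene substituents put C4 and the C8 methyl cis. The cis relationship of the C8 methyl and the C11 carbon, which the chosen plan must secure by the order of two alkylations, therefore comes directly if the fusion is trans. On ring-forming economy alternative 1 is the better plan.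
- Against: the diene terminus C5 is fully substituted and carries an inward methyl group, which disfavours the s-cis conformer. The dienophile is trisubstituted, so two quaternary carbons (C5 and C9) must form in the same transition state. Control of trans against cis fusion in decatrienes of this kind is usually modest. Absolute configuration would rest on the single C4 centre of A1 or on a chiral Lewis acid. After the cycloaddition the arene must still be added to a neopentyl aldehyde, the benzylic oxygen removed and the C6=C7 bond hydrogenated.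
- Comparison: mechanistically it is a pericyclic step with partly geometry-derived control against a stepwise ionic sequence with substrate control. Structurally it builds the ring system earlier but brings the arene in late on a hindered carbon. In step count the two plans should come out about equal once the enantioselective synthesis of A1 and the late arylation and deoxygenation are counted; the chosen plan rests on better-charted reactivity.

Alternative 2: The cut removes C3–C4 and the C12–C13 bond of the side chain. Ring A is closed by an intramolecular [2+2] photocycloaddition of a dioxinone, tethered through C1–C2 to C10, onto a vinyl group on C5, and the cyclobutane is then opened by retro-aldol (de Mayo) fragmentation.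
- Forward step: irradiation of A3 near 300 nm would give photoadduct A4; hydrolytic fragmentation would then reveal the C3 ketone and the complete propanoic acid chain at once.
- In favour: ring A, the C3 carbonyl and the whole side chain with its carboxyl group come from two operations. No bond has to be made to a C4 that becomes quaternary, no carboxyl carbon is wasted, and a light-driven bond formation is little affected by the congestion around C5. For this last stage alternative 2 is better than the Dieckmann, Michael and decarboxylation sequence.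
- Against: A3 already contains the whole C8–C9–C10–C5 array, so the central stereochemical problem is untouched and would still need a step like the chosen key step. A vinyl group cannot be placed on a tetrasubstituted enolate by simple alkylation and would have to be derived from an acetate arm in several steps. The dioxinone has to be built on the C1–C2 arm. The electron-rich dimethoxyarene absorbs in the same region and may act as competing chromophore or quencher.
- Comparison: photochemical cycloaddition and fragmentation against enolate chemistry for ring A. The two plans are equal on ring B, which makes the same demand in both. Total step count should be about equal, because the steps saved after ring closure are spent on the vinyl group and the dioxinone.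

Alternative 3: The cut removes C9–C10 and C4–C5 and opens both rings to an achiral polyene.
- Forward step: a silyl triflate such as t-BuMe2SiOTf, or a confined chiral silylium catalyst, would activate the C7 enone of A5. The C5=C10 alkene would attack C9 and the C3 silyl enol ether would capture the C5 cation, giving trans-decalin A6 with the C3 ketone, the C4 chain and a C7 silyl enol ether.
- In favour: both rings and C5, C9, C10 (and C4) would form in one catalytic step from a linear precursor that can be assembled convergently. E-alkene geometry and a chair–chair transition state give the trans fusion. Absolute control could come from the catalyst, not from an early stereocentre. The C3 ketone and the propanoate arise directly. In step economy and convergence alternative 3 is clearly the better plan.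
- Against: the C8 methyl is missing and would have to be introduced afterwards through the C7 enolate. Kinetic axial methylation anti to the axial C9 methyl could give the required β configuration, but that centre then sits next to a carbonyl and can epimerise to the equatorial, wrong isomer. The C7 oxygen must then be removed in the presence of the C3 ketone. The initiating carbon C9 is fully substituted, so C–C bond formation competes with proton loss. The arene can intercept the C5 cation by a six-membered Friedel–Crafts closure in place of the enol ether.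
- Comparison: a cationic cascade under catalyst control against organocopper and enolate chemistry under substrate control. The alternative is shorter, but its weakest points (C8 configuration, chemoselectivity of the cation) fall on exactly the features that set this target apart. The chosen plan sets C8 first and lets it direct C9, C10 and C5.

Key step: step 12

Remark on the chemistry: locants C1–C11 are those of the target decalin and are kept for all intermediates; β is the face of ring B bearing the C8 methyl and the C9 arylmethyl group, α the opposite face. Compound 1 is assumed to be purchased. Where a SMILES string fixes a centre that is erased later (16–18, 33, 34), it shows the diastereomer expected to predominate.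

## Steps

Step 1  
Reactants: 1 4-methoxy-2-methylphenol  
Product: 2 2-hydroxy-5-methoxy-3-methylbenzaldehyde  
Conditions: MgCl2, Et3N, (CH2O)n, MeCN, reflux  
Reagents that add atoms: paraformaldehyde (as formaldehyde), `C=O`  
Why: Magnesium phenoxide-directed ortho-formylation (Casnati–Skattebøl type): the aryloxymagnesium species delivers formaldehyde to the only free ortho position and a second formaldehyde oxidises the benzylic alkoxide to the aldehyde.

Step 2  
Reactants: 2 2-hydroxy-5-methoxy-3-methylbenzaldehyde  
Product: 3 2,5-dimethoxy-3-methylbenzaldehyde  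
Conditions: MeI, K2CO3, DMF, rt  
Reagents that add atoms: iodomethane, `CI`  
Why: Williamson O-methylation of the phenol; methyl ethers are chosen because they survive every base, organometallic reagent and oxidant used later.

Step 3  
Reactants: 3 2,5-dimethoxy-3-methylbenzaldehyde; 4 cyclohexane-1,3-dione  
Product: 6 2-[(2,5-dimethoxy-3-methylphenyl)methyl]cyclohexane-1,3-dione, via arylidene dione 5 (not isolated)  
Conditions: Hantzsch ester, L-proline (20 mol%), CH2Cl2, rt  
Reagents that add atoms: none  
Why: Organocatalytic three-component reductive alkylation: a proline-mediated Knoevenagel condensation gives 5, which is reduced at once by hydride transfer from the Hantzsch ester, so only C-alkylation at C2 of the dione can result and no benzylic halide is needed.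

Step 4  
Reactants: 6 2-[(2,5-dimethoxy-3-methylphenyl)methyl]cyclohexane-1,3-dione  
Product: 7 2-[(2,5-dimethoxy-3-methylphenyl)methyl]-3-(2-methylpropoxy)cyclohex-2-en-1-one  
Conditions: iBuOH, TsOH·H2O (cat.), toluene, reflux (Dean–Stark)  
Reagents that add atoms: 2-methylpropan-1-ol, `CC(C)CO`  
Why: Acid-catalysed enol etherification of a 2-substituted 1,3-dione with azeotropic removal of water; the vinylogous ester differentiates the two carbonyl groups.

Step 5  
Reactants: 7 2-[(2,5-dimethoxy-3-methylphenyl)methyl]-3-(2-methylpropoxy)cyclohex-2-en-1-one  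
Product: 9 2-[(2,5-dimethoxy-3-methylphenyl)methyl]cyclohex-2-en-1-one, via allylic alcohol 8 (not isolated)  
Conditions: LiAlH4, Et2O, 0 °C; then 2 M HCl, rt  
Reagents that add atoms: water, `O`  
Why: 1,2-Reduction of the vinylogous ester followed by acid hydrolysis of the enol ether and loss of water from 8 (the reduction–hydrolysis half of a Stork–Danheiser sequence) gives the 2-substituted cyclohexenone.

Step 6  
Reactants: 9 2-[(2,5-dimethoxy-3-methylphenyl)methyl]cyclohex-2-en-1-one  
Product: 11 (2S,3S)-2-[(2,5-dimethoxy-3-methylphenyl)methyl]-2,3-dimethylcyclohexan-1-one, via magnesium enolate 10 (not isolated)  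
Conditions: MeMgBr, Cu(OTf)2 (5 mol%), chiral imidazolium salt as carbene precursor (7 mol%, enantiomer that gives the 3S adduct), Et2O, −30 °C; then MeI, DMPU, −30 °C → rt  
Reagents that add atoms: methylmagnesium bromide, `C[Mg]Br`; iodomethane, `CI`  
Why: Copper-catalysed asymmetric conjugate addition of a methyl Grignard reagent to an α-substituted cyclohexenone with trapping of the enolate; the chiral carbene–copper complex sets C8 by face-selective methyl transfer. MeI then attacks the C9 enolate carbon axially and anti to the adjacent C8 methyl, which places the new C9 methyl trans and the arylmethyl group cis to the C8 methyl.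

Step 7  
Reactants: 11 (2S,3S)-2-[(2,5-dimethoxy-3-methylphenyl)methyl]-2,3-dimethylcyclohexan-1-one  
Product: 13 (2S,3S)-2-[(2,5-dimethoxy-3-methylphenyl)methyl]-2,3,6-trimethylcyclohexan-1-one (both C6 epimers), via lithium enolate 12 (not isolated)  
Conditions: LiN(iPr)2, THF, −78 °C; MeI, −78 → 0 °C  
Reagents that add atoms: iodomethane, `CI`  
Why: Kinetic enolate alkylation; C2 is quaternary, so the base can deprotonate only C6 (the future C5) and the regiochemistry is unambiguous. The new centre is a mixture and is erased in step 8.

Step 8  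
Reactants: 13 (2S,3S)-2-[(2,5-dimethoxy-3-methylphenyl)methyl]-2,3,6-trimethylcyclohexan-1-one (both C6 epimers)  
Product: 15 (5S,6S)-6-[(2,5-dimethoxy-3-methylphenyl)methyl]-2,5,6-trimethylcyclohex-2-en-1-one, via silyl enol ether 14 (not isolated)  
Conditions: Me3SiOTf, Et3N, CH2Cl2, 0 °C → rt; then Pd(OAc)2, MeCN, rt  
Reagents that add atoms: none  
Why: Saegusa–Ito oxidation: soft enolisation gives the only possible silyl enol ether 14, and the divalent palladium enolate formed from it undergoes β-hydride elimination toward the ring CH2 to give the conjugated trisubstituted enone.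

Step 9  
Reactants: 15 (5S,6S)-6-[(2,5-dimethoxy-3-methylphenyl)methyl]-2,5,6-trimethylcyclohex-2-en-1-one  
Product: 16 (3S,4S)-3-[(2,5-dimethoxy-3-methylphenyl)methyl]-1,3,4-trimethyl-7-oxabicyclo[4.1.0]heptan-2-one (epoxide trans to the C4 methyl)  
Conditions: 30% H2O2, NaOH, MeOH, 0 °C → rt  
Reagents that add atoms: hydrogen peroxide, `OO`  
Why: Weitz–Scheffer nucleophilic epoxidation of an α-methyl enone (hydroperoxide adds to the unhindered β-CH, then the ring closes with loss of hydroxide). Attack anti to the C8 methyl is expected, but both epoxide centres are erased in steps 10 and 11.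

Step 10  
Reactants: 16 (3S,4S)-3-[(2,5-dimethoxy-3-methylphenyl)methyl]-1,3,4-trimethyl-7-oxabicyclo[4.1.0]heptan-2-one (epoxide trans to the C4 methyl)  
Product: 18 (4S,5S)-4-[(2,5-dimethoxy-3-methylphenyl)methyl]-2,4,5-trimethylcyclohex-2-en-1-ol, via epoxy hydrazone 17 (not isolated)  
Conditions: N2H4·H2O, AcOH (cat.), MeOH, 0 °C → rt  
Reagents that add atoms: none  
Why: Wharton transposition: hydrazone 17 opens the epoxide to a vinyl diazene that loses N2, which moves the double bond to C5=C10 and leaves the hydroxyl on C6. Hydrazine is small and an α-epoxy ketone is an activated carbonyl, which should offset the hindrance at C10.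

Step 11  
Reactants: 18 (4S,5S)-4-[(2,5-dimethoxy-3-methylphenyl)methyl]-2,4,5-trimethylcyclohex-2-en-1-ol  
Product: 19 (4S,5S)-4-[(2,5-dimethoxy-3-methylphenyl)methyl]-2,4,5-trimethylcyclohex-2-en-1-one  
Conditions: Dess–Martin periodinane, NaHCO3, CH2Cl2, rt  
Reagents that add atoms: none  
Why: Hypervalent-iodine oxidation of a secondary allylic alcohol to the conjugated enone under buffered conditions; C8 and C9 cannot be epimerised through this carbonyl.

Step 12  
Reactants: 19 (4S,5S)-4-[(2,5-dimethoxy-3-methylphenyl)methyl]-2,4,5-trimethylcyclohex-2-en-1-one; 20 2-(2-bromoethyl)-1,3-dioxolane; 21 tert-butyl 2-bromoacetate  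
Product: 24 tert-butyl 2-[(1S,2R,3S,4S)-3-[(2,5-dimethoxy-3-methylphenyl)methyl]-2-[2-(1,3-dioxolan-2-yl)ethyl]-1,3,4-trimethyl-6-oxocyclohexyl]acetate, via silyl enol ether 22 (not isolated), via lithium enolate 23 (not isolated)  
Conditions: 20, Mg, THF, 25 °C; CuBr·SMe2 (20 mol%), Me3SiCl, THF, −78 → −30 °C; volatiles removed, pentane, filtration; MeLi, THF, 0 °C → rt; then 21, HMPA, −78 → 0 °C  
Reagents that add atoms: none  
Why: The Grignard reagent of 20 is transmetalated to a monovalent organocopper species that forms a π-complex with the C5=C10 bond of 19, adds at C10 to give a trivalent copper intermediate and reductively eliminates while Me3SiCl traps the enolate as 22; MeLi then cleaves the Si–O bond to the regiodefined lithium enolate 23, which attacks 21 at C5 in an SN2 step. The closest known reaction type is the copper-mediated conjugate addition of a functionalised Grignard reagent to a cyclohexenone followed by trans-selective alkylation of the regenerated enolate (vicinal difunctionalisation of an enone). No ring is closed; only the bonds C10–C1 and C5–C4 are formed. C10 is controlled by the existing C8 and C9 centres: the β face carries the C8 methyl and the C9 arylmethyl group, one of which is axial in either half-chair, so the reagent should enter axially from the α face. C5 is controlled by the new C10 substituent: the enolate should hold the C10 arm pseudoaxial to avoid allylic strain with the C5 methyl, and the electrophile should enter antiperiplanar to it from the β face, which puts C4 trans to C1 and the C5 methyl on the α face. The step needs 1,4- over 1,2-addition (secured by copper and Me3SiCl), a single enolate regioisomer and C- over O-alkylation (secured by the silyl enol ether and MeLi protocol, the polar additive and the reactive α-halo ester), and tolerance of the acetal and the ester (the acetal is inert to all reagents and 21 is added only after MeLi is consumed). The trans relationship of the two arms and the quaternary C5 are thereby fixed before ring A exists.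

Step 13  
Reactants: 24 tert-butyl 2-[(1S,2R,3S,4S)-3-[(2,5-dimethoxy-3-methylphenyl)methyl]-2-[2-(1,3-dioxolan-2-yl)ethyl]-1,3,4-trimethyl-6-oxocyclohexyl]acetate  
Product: 26 tert-butyl 2-[5-[(2,5-dimethoxy-3-methylphenyl)methyl]-6-[2-(1,3-dioxolan-2-yl)ethyl]-1,4,5-trimethyl-2-(trifluoromethanesulfonyloxy)cyclohex-2-en-1-yl]acetate (stereocentres as in 24), via potassium enolate 25 (not isolated)  
Conditions: KN(SiMe3)2, THF, −78 °C; PhNTf2, −78 → 0 °C  
Reagents that add atoms: N-phenylbis(trifluoromethanesulfonimide), `O=S(=O)(N(c1ccccc1)S(=O)(=O)C(F)(F)F)C(F)(F)F`  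
Why: Kinetic deprotonation at C7, the only α-carbon with hydrogen (C5 is quaternary), and O-sulfonylation give the enol triflate; the ketone is more acidic than the tert-butyl ester, so one equivalent of base suffices. This first stage of the deoxygenation avoids hydrazine and hydride, which would cyclise onto the ester.

Step 14  
Reactants: 26 tert-butyl 2-[5-[(2,5-dimethoxy-3-methylphenyl)methyl]-6-[2-(1,3-dioxolan-2-yl)ethyl]-1,4,5-trimethyl-2-(trifluoromethanesulfonyloxy)cyclohex-2-en-1-yl]acetate (stereocentres as in 24)  
Product: 27 tert-butyl 2-[5-[(2,5-dimethoxy-3-methylphenyl)methyl]-6-[2-(1,3-dioxolan-2-yl)ethyl]-1,4,5-trimethylcyclohex-2-en-1-yl]acetate (stereocentres as in 24)  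
Conditions: Pd(OAc)2 (5 mol%), PPh3, HCO2H, Bu3N, DMF, 60 °C  
Reagents that add atoms: none  
Why: Palladium-catalysed formate reduction of an enol triflate (oxidative addition to zerovalent palladium, formate exchange, decarboxylation, reductive elimination); acetal and tert-butyl ester are inert in the amine-buffered medium.

Step 15  
Reactants: 27 tert-butyl 2-[5-[(2,5-dimethoxy-3-methylphenyl)methyl]-6-[2-(1,3-dioxolan-2-yl)ethyl]-1,4,5-trimethylcyclohex-2-en-1-yl]acetate (stereocentres as in 24)  
Product: 28 tert-butyl 2-[3-[(2,5-dimethoxy-3-methylphenyl)methyl]-2-[2-(1,3-dioxolan-2-yl)ethyl]-1,3,4-trimethylcyclohexyl]acetate (stereocentres as in 24)  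
Conditions: H2 (1 atm), Pd/C, EtOAc, rt  
Reagents that add atoms: none  
Why: Heterogeneous hydrogenation of the cis-disubstituted C6=C7 alkene; no stereocentre is created and the aryl ethers, acetal and ester are untouched.

Step 16  
Reactants: 28 tert-butyl 2-[3-[(2,5-dimethoxy-3-methylphenyl)methyl]-2-[2-(1,3-dioxolan-2-yl)ethyl]-1,3,4-trimethylcyclohexyl]acetate (stereocentres as in 24)  
Product: 29 tert-butyl 2-[3-[(2,5-dimethoxy-3-methylphenyl)methyl]-1,3,4-trimethyl-2-(3-oxopropyl)cyclohexyl]acetate (stereocentres as in 24)  
Conditions: 1 M HCl, THF, rt  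
Reagents that add atoms: water, `O`  
Why: Acid-catalysed acetal hydrolysis; dilute aqueous acid at room temperature unmasks the aldehyde while the tert-butyl ester, which needs strong anhydrous acid, survives.

Step 17  
Reactants: 29 tert-butyl 2-[3-[(2,5-dimethoxy-3-methylphenyl)methyl]-1,3,4-trimethyl-2-(3-oxopropyl)cyclohexyl]acetate (stereocentres as in 24)  
Product: 30 methyl 3-[6-(2-tert-butoxy-2-oxoethyl)-2-[(2,5-dimethoxy-3-methylphenyl)methyl]-2,3,6-trimethylcyclohexyl]propanoate (stereocentres as in 24)  
Conditions: iodine, KOH, MeOH, 0 °C  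
Reagents that add atoms: methanol, `CO`  
Why: Oxidative esterification of an aldehyde: the methanol hemiacetal is oxidised by hypoiodite to the methyl ester in one operation, which brings C3 to the oxidation level needed for a Claisen-type ring closure.

Step 18  
Reactants: 30 methyl 3-[6-(2-tert-butoxy-2-oxoethyl)-2-[(2,5-dimethoxy-3-methylphenyl)methyl]-2,3,6-trimethylcyclohexyl]propanoate (stereocentres as in 24)  
Product: 31 tert-butyl (4aR,5S,6S,8aR)-5-[(2,5-dimethoxy-3-methylphenyl)methyl]-5,6,8a-trimethyl-2-oxodecahydronaphthalene-1-carboxylate  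
Conditions: KOtBu, THF (0.01 M), 0 °C → rt; then 1 M HCl  
Reagents that add atoms: none  
Why: Dieckmann condensation (6-exo-trig): the C4 enolate of the tert-butyl ester attacks the C3 methyl ester, while the reverse mode would need attack on the hindered tert-butyl ester carbonyl and is suppressed. Deprotonation of the β-keto ester drives the closure, and the trans ring fusion is already fixed by C5 and C10.

Step 19  
Reactants: 31 tert-butyl (4aR,5S,6S,8aR)-5-[(2,5-dimethoxy-3-methylphenyl)methyl]-5,6,8a-trimethyl-2-oxodecahydronaphthalene-1-carboxylate; 32 tert-butyl prop-2-enoate  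
Product: 33 tert-butyl (1S,4aR,5S,6S,8aR)-1-(3-tert-butoxy-3-oxopropyl)-5-[(2,5-dimethoxy-3-methylphenyl)methyl]-5,6,8a-trimethyl-2-oxodecahydronaphthalene-1-carboxylate  
Conditions: KOtBu (10 mol%), tBuOH/THF, 0 °C → rt  
Reagents that add atoms: none  
Why: Michael addition of a β-keto ester to an acrylate under catalytic base; the ester on C4 makes it the only doubly activated position of ring A. Attack anti to the axial C5 methyl is expected, but the C4 configuration is erased in step 20.

Step 20  
Reactants: 33 tert-butyl (1S,4aR,5S,6S,8aR)-1-(3-tert-butoxy-3-oxopropyl)-5-[(2,5-dimethoxy-3-methylphenyl)methyl]-5,6,8a-trimethyl-2-oxodecahydronaphthalene-1-carboxylate  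
Product: 35 3-[(1S,4aR,5S,6S,8aR)-5-[(2,5-dimethoxy-3-methylphenyl)methyl]-5,6,8a-trimethyl-2-oxodecahydronaphthalen-1-yl]propanoic acid, via keto diacid 34 (not isolated)  
Conditions: CF3CO2H, CH2Cl2, rt; then toluene, 90 °C  
Reagents that add atoms: none  
Why: Acidolysis of both tert-butyl esters (loss of isobutene) and thermal decarboxylation of the β-keto acid 34 through a six-membered transition state. The enol is protonated axially on the β face, anti to the C5 methyl, so the chain ends equatorial (4S in target numbering C4), which is also the thermodynamic epimer.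

Step 21  
Reactants: 35 3-[(1S,4aR,5S,6S,8aR)-5-[(2,5-dimethoxy-3-methylphenyl)methyl]-5,6,8a-trimethyl-2-oxodecahydronaphthalen-1-yl]propanoic acid  
Product: 36 3-[(1S,4aR,5S,6S,8aR)-5-[(2,5-dihydroxy-3-methylphenyl)methyl]-5,6,8a-trimethyl-2-oxodecahydronaphthalen-1-yl]propanoic acid  
Conditions: BBr3, CH2Cl2, −78 → 0 °C; aqueous NaHCO3/Na2S2O4 work-up under argon  
Reagents that add atoms: none  
Why: Lewis-acid ether cleavage: BBr3 coordinates each methoxy oxygen and bromide removes the methyl group by SN2. Ketone and acid are tolerated at low temperature, and the reductive work-up under argon protects the hydroquinone.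

## Compound list

1 | 4-methoxy-2-methylphenol | `Cc1cc(OC)ccc1O` | starting material  
2 | 2-hydroxy-5-methoxy-3-methylbenzaldehyde | `Cc1cc(OC)cc(C=O)c1O` | intermediate  
3 | 2,5-dimethoxy-3-methylbenzaldehyde | `Cc1cc(OC)cc(C=O)c1OC` | intermediate  
4 | cyclohexane-1,3-dione | `O=C1CCCC(=O)C1` | starting material  
5 | 2-[(2,5-dimethoxy-3-methylphenyl)methylidene]cyclohexane-1,3-dione | `Cc1cc(OC)cc(C=C2C(=O)CCCC2=O)c1OC` | intermediate  
6 | 2-[(2,5-dimethoxy-3-methylphenyl)methyl]cyclohexane-1,3-dione | `Cc1cc(OC)cc(CC2C(=O)CCCC2=O)c1OC` | intermediate  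
7 | 2-[(2,5-dimethoxy-3-methylphenyl)methyl]-3-(2-methylpropoxy)cyclohex-2-en-1-one | `Cc1cc(OC)cc(CC2=C(OCC(C)C)CCCC2=O)c1OC` | intermediate  
8 | 2-[(2,5-dimethoxy-3-methylphenyl)methyl]-3-(2-methylpropoxy)cyclohex-2-en-1-ol (racemic) | `Cc1cc(OC)cc(CC2=C(OCC(C)C)CCCC2O)c1OC` | intermediate  
9 | 2-[(2,5-dimethoxy-3-methylphenyl)methyl]cyclohex-2-en-1-one | `Cc1cc(OC)cc(CC2=CCCCC2=O)c1OC` | intermediate  
10 | bromomagnesium (3S)-2-[(2,5-dimethoxy-3-methylphenyl)methyl]-3-methylcyclohex-1-en-1-olate | `Cc1cc(OC)cc(CC2=C(O[Mg]Br)CCC[C@@H]2C)c1OC` | intermediate  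
11 | (2S,3S)-2-[(2,5-dimethoxy-3-methylphenyl)methyl]-2,3-dimethylcyclohexan-1-one | `Cc1cc(OC)cc(C[C@]2(C)C(=O)CCC[C@@H]2C)c1OC` | intermediate  
12 | lithium (5S,6S)-6-[(2,5-dimethoxy-3-methylphenyl)methyl]-5,6-dimethylcyclohex-1-en-1-olate | `Cc1cc(OC)cc(C[C@]2(C)C(O[Li])=CCC[C@@H]2C)c1OC` | intermediate  
13 | (2S,3S)-2-[(2,5-dimethoxy-3-methylphenyl)methyl]-2,3,6-trimethylcyclohexan-1-one (both C6 epimers; C6 left open in the SMILES) | `Cc1cc(OC)cc(C[C@]2(C)C(=O)C(C)CC[C@@H]2C)c1OC` | intermediate  
14 | {[(5S,6S)-6-[(2,5-dimethoxy-3-methylphenyl)methyl]-2,5,6-trimethylcyclohex-1-en-1-yl]oxy}trimethylsilane | `Cc1cc(OC)cc(C[C@]2(C)C(O[Si](C)(C)C)=C(C)CC[C@@H]2C)c1OC` | intermediate  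
15 | (5S,6S)-6-[(2,5-dimethoxy-3-methylphenyl)methyl]-2,5,6-trimethylcyclohex-2-en-1-one | `Cc1cc(OC)cc(C[C@]2(C)C(=O)C(C)=CC[C@@H]2C)c1OC` | intermediate  
16 | (3S,4S)-3-[(2,5-dimethoxy-3-methylphenyl)methyl]-1,3,4-trimethyl-7-oxabicyclo[4.1.0]heptan-2-one (epoxide trans to the C4 methyl) | `Cc1cc(OC)cc(C[C@]2(C)C(=O)[C@@]3(C)O[C@H]3C[C@@H]2C)c1OC` | intermediate  
17 | hydrazone of 16 | `Cc1cc(OC)cc(C[C@]2(C)C(=NN)[C@@]3(C)O[C@H]3C[C@@H]2C)c1OC` | intermediate  
18 | (4S,5S)-4-[(2,5-dimethoxy-3-methylphenyl)methyl]-2,4,5-trimethylcyclohex-2-en-1-ol (hydroxyl trans to the C5 methyl) | `Cc1cc(OC)cc(C[C@]2(C)C=C(C)[C@@H](O)C[C@@H]2C)c1OC` | intermediate  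
19 | (4S,5S)-4-[(2,5-dimethoxy-3-methylphenyl)methyl]-2,4,5-trimethylcyclohex-2-en-1-one | `Cc1cc(OC)cc(C[C@]2(C)C=C(C)C(=O)C[C@@H]2C)c1OC` | intermediate  
20 | 2-(2-bromoethyl)-1,3-dioxolane | `BrCCC1OCCO1` | starting material  
21 | tert-butyl 2-bromoacetate | `CC(C)(C)OC(=O)CBr` | starting material  
22 | {[(3R,4S,5S)-4-[(2,5-dimethoxy-3-methylphenyl)methyl]-3-[2-(1,3-dioxolan-2-yl)ethyl]-2,4,5-trimethylcyclohex-1-en-1-yl]oxy}trimethylsilane | `Cc1cc(OC)cc(C[C@]2(C)[C@@H](CCC3OCCO3)C(C)=C(O[Si](C)(C)C)C[C@@H]2C)c1OC` | intermediate  
23 | lithium (3R,4S,5S)-4-[(2,5-dimethoxy-3-methylphenyl)methyl]-3-[2-(1,3-dioxolan-2-yl)ethyl]-2,4,5-trimethylcyclohex-1-en-1-olate | `Cc1cc(OC)cc(C[C@]2(C)[C@@H](CCC3OCCO3)C(C)=C(O[Li])C[C@@H]2C)c1OC` | intermediate  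
24 | tert-butyl 2-[(1S,2R,3S,4S)-3-[(2,5-dimethoxy-3-methylphenyl)methyl]-2-[2-(1,3-dioxolan-2-yl)ethyl]-1,3,4-trimethyl-6-oxocyclohexyl]acetate | `Cc1cc(OC)cc(C[C@]2(C)[C@@H](CCC3OCCO3)[C@](C)(CC(=O)OC(C)(C)C)C(=O)C[C@@H]2C)c1OC` | intermediate  
25 | potassium C6–C7 enolate of 24 | `Cc1cc(OC)cc(C[C@]2(C)[C@@H](CCC3OCCO3)[C@](C)(CC(=O)OC(C)(C)C)C(O[K])=C[C@@H]2C)c1OC` | intermediate  
26 | tert-butyl 2-[5-[(2,5-dimethoxy-3-methylphenyl)methyl]-6-[2-(1,3-dioxolan-2-yl)ethyl]-1,4,5-trimethyl-2-(trifluoromethanesulfonyloxy)cyclohex-2-en-1-yl]acetate (stereocentres as in 24) | `Cc1cc(OC)cc(C[C@]2(C)[C@@H](CCC3OCCO3)[C@](C)(CC(=O)OC(C)(C)C)C(OS(=O)(=O)C(F)(F)F)=C[C@@H]2C)c1OC` | intermediate  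
27 | tert-butyl 2-[5-[(2,5-dimethoxy-3-methylphenyl)methyl]-6-[2-(1,3-dioxolan-2-yl)ethyl]-1,4,5-trimethylcyclohex-2-en-1-yl]acetate (stereocentres as in 24) | `Cc1cc(OC)cc(C[C@]2(C)[C@@H](CCC3OCCO3)[C@](C)(CC(=O)OC(C)(C)C)C=C[C@@H]2C)c1OC` | intermediate  
28 | tert-butyl 2-[3-[(2,5-dimethoxy-3-methylphenyl)methyl]-2-[2-(1,3-dioxolan-2-yl)ethyl]-1,3,4-trimethylcyclohexyl]acetate (stereocentres as in 24) | `Cc1cc(OC)cc(C[C@]2(C)[C@@H](CCC3OCCO3)[C@](C)(CC(=O)OC(C)(C)C)CC[C@@H]2C)c1OC` | intermediate  
29 | tert-butyl 2-[3-[(2,5-dimethoxy-3-methylphenyl)methyl]-1,3,4-trimethyl-2-(3-oxopropyl)cyclohexyl]acetate (stereocentres as in 24) | `Cc1cc(OC)cc(C[C@]2(C)[C@@H](CCC=O)[C@](C)(CC(=O)OC(C)(C)C)CC[C@@H]2C)c1OC` | intermediate  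
30 | methyl 3-[6-(2-tert-butoxy-2-oxoethyl)-2-[(2,5-dimethoxy-3-methylphenyl)methyl]-2,3,6-trimethylcyclohexyl]propanoate (stereocentres as in 24) | `Cc1cc(OC)cc(C[C@]2(C)[C@@H](CCC(=O)OC)[C@](C)(CC(=O)OC(C)(C)C)CC[C@@H]2C)c1OC` | intermediate  
31 | tert-butyl (4aR,5S,6S,8aR)-5-[(2,5-dimethoxy-3-methylphenyl)methyl]-5,6,8a-trimethyl-2-oxodecahydronaphthalene-1-carboxylate (C1 enolisable, left open) | `Cc1cc(OC)cc(C[C@]2(C)[C@H]3CCC(=O)C(C(=O)OC(C)(C)C)[C@]3(C)CC[C@@H]2C)c1OC` | intermediate  
32 | tert-butyl prop-2-enoate | `C=CC(=O)OC(C)(C)C` | starting material  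
33 | tert-butyl (1S,4aR,5S,6S,8aR)-1-(3-tert-butoxy-3-oxopropyl)-5-[(2,5-dimethoxy-3-methylphenyl)methyl]-5,6,8a-trimethyl-2-oxodecahydronaphthalene-1-carboxylate | `Cc1cc(OC)cc(C[C@]2(C)[C@H]3CCC(=O)[C@@](CCC(=O)OC(C)(C)C)(C(=O)OC(C)(C)C)[C@]3(C)CC[C@@H]2C)c1OC` | intermediate  
34 | (1S,4aR,5S,6S,8aR)-1-(2-carboxyethyl)-5-[(2,5-dimethoxy-3-methylphenyl)methyl]-5,6,8a-trimethyl-2-oxodecahydronaphthalene-1-carboxylic acid | `Cc1cc(OC)cc(C[C@]2(C)[C@H]3CCC(=O)[C@@](CCC(=O)O)(C(=O)O)[C@]3(C)CC[C@@H]2C)c1OC` | intermediate  
35 | 3-[(1S,4aR,5S,6S,8aR)-5-[(2,5-dimethoxy-3-methylphenyl)methyl]-5,6,8a-trimethyl-2-oxodecahydronaphthalen-1-yl]propanoic acid | `Cc1cc(OC)cc(C[C@]2(C)[C@H]3CCC(=O)[C@@H](CCC(=O)O)[C@]3(C)CC[C@@H]2C)c1OC` | intermediate  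
36 | 3-[(1S,4aR,5S,6S,8aR)-5-[(2,5-dihydroxy-3-methylphenyl)methyl]-5,6,8a-trimethyl-2-oxodecahydronaphthalen-1-yl]propanoic acid | `Cc1cc(O)cc(C[C@]2(C)[C@H]3CCC(=O)[C@@H](CCC(=O)O)[C@]3(C)CC[C@@H]2C)c1O` | target  

## Step count and least certain steps

Total: 21 steps. Longest linear sequence: 21 steps (1 → 36); 4, 20, 21 and 32 are purchased and enter directly.

Step 12 (key step). The most likely failure is at the C5 alkylation. The hindered tetrasubstituted enolate may be quenched by proton transfer from the α-halo ester, may alkylate on oxygen, or may lose its trans facial preference because the β-face trajectory passes the C9 arylmethyl group. At C10, addition next to the quaternary C9 may be slow enough for 1,2-addition to compete. Fallback, from 19 back to 24: the conjugate addition is run on its own and 22 is isolated. Enolate 23 is then treated with allyl iodide, a smaller and more reactive electrophile with no acidic hydrogen, to give the C5 allyl ketone F1. Oxidative cleavage (OsO4 cat., NaIO4, 2,6-lutidine) gives the aldehyde F2, chlorite oxidation (NaClO2, NaH2PO4, 2-methylbut-2-ene) gives the acid F3, and esterification (Boc2O, DMAP, tBuOH) rejoins the route at 24.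

Step 6. Enantiofacial discrimination or turnover may be insufficient in the copper-catalysed methyl addition, because α-substituted enones are slow acceptors and the arylmethyl group is larger than the substituents such catalysts are usually tuned for. C-methylation of the magnesium enolate may also be incomplete. Fallback, from 3 back to 11: 3 is reduced (NaBH4, MeOH) to the benzylic alcohol F4 and converted (PBr3, Et2O) into the benzylic bromide F5. Purchased cyclohex-2-en-1-one is subjected to the well-established copper/phosphoramidite-catalysed addition of Me2Zn, and the zinc enolate is trapped with F5 (HMPA) to give the trans ketone F6. Thermodynamic silylation (Me3SiCl, NaI, Et3N, MeCN) gives the more substituted silyl enol ether F7, and MeLi followed by MeI gives 11 with the same anti selectivity as in step 6.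

Step 10. Hydrazone formation may be slow at the C10 carbonyl, which lies between the quaternary C9 and the fully substituted epoxide carbon, so that epoxide opening by hydrazine or azine formation competes. Fallback, from 13 back to 19 (steps 8–11 are bypassed): 13 is converted (KN(SiMe3)2; PhNTf2) into the enol triflate F8 and reduced (Pd(OAc)2, PPh3, HCO2H, Bu3N) to the trisubstituted alkene F9. Allylic oxidation at C6, the only ring allylic CH2 (CrO3, 3,5-dimethylpyrazole, CH2Cl2, −20 °C), then gives 19.

Step 19. C–C bond formation may be slow because C4 becomes quaternary next to the quaternary C5, leaving room for acrylate oligomerisation or retro-Michael cleavage. Fallback, from 31 back to 35: O-allylation (allyl bromide, K2CO3, acetone) gives the allyl enol ether F10, and a Claisen rearrangement (toluene, 110 °C) delivers the allyl group intramolecularly to C4 to give F11. Hydroboration (9-BBN; NaBO3) gives the primary alcohol F12 and oxidation (TEMPO, PhI(OAc)2, MeCN/H2O) gives the acid F13. The conditions of step 20 then give 35 by way of 34.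

Step 21. Cleavage of the methyl ether flanked by two ortho substituents may be incomplete, the hydroquinone may be oxidised during work-up, or the δ-keto acid may close to an enol lactone under the Lewis acid. Fallback, from 35 back to 36: oxidative demethylation ((NH4)2Ce(NO3)6, MeCN/H2O, 0 °C) gives the quinone F14, which is reduced (Na2S2O4, EtOAc/H2O) to 36.

## Further compounds

F1 | step 12 | 4-[(2,5-dimethoxy-3-methylphenyl)methyl]-3-[2-(1,3-dioxolan-2-yl)ethyl]-2,4,5-trimethyl-2-(prop-2-en-1-yl)cyclohexan-1-one (stereocentres as in 24) | `Cc1cc(OC)cc(C[C@]2(C)[C@@H](CCC3OCCO3)[C@](C)(CC=C)C(=O)C[C@@H]2C)c1OC`  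
F2 | step 12 | 2-[3-[(2,5-dimethoxy-3-methylphenyl)methyl]-2-[2-(1,3-dioxolan-2-yl)ethyl]-1,3,4-trimethyl-6-oxocyclohexyl]acetaldehyde (stereocentres as in 24) | `Cc1cc(OC)cc(C[C@]2(C)[C@@H](CCC3OCCO3)[C@](C)(CC=O)C(=O)C[C@@H]2C)c1OC`  
F3 | step 12 | 2-[3-[(2,5-dimethoxy-3-methylphenyl)methyl]-2-[2-(1,3-dioxolan-2-yl)ethyl]-1,3,4-trimethyl-6-oxocyclohexyl]acetic acid (stereocentres as in 24) | `Cc1cc(OC)cc(C[C@]2(C)[C@@H](CCC3OCCO3)[C@](C)(CC(=O)O)C(=O)C[C@@H]2C)c1OC`  
F4 | step 6 | (2,5-dimethoxy-3-methylphenyl)methanol | `Cc1cc(OC)cc(CO)c1OC`  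
F5 | step 6 | 1-(bromomethyl)-2,5-dimethoxy-3-methylbenzene | `Cc1cc(OC)cc(CBr)c1OC`  
F6 | step 6 | (2R,3S)-2-[(2,5-dimethoxy-3-methylphenyl)methyl]-3-methylcyclohexan-1-one | `Cc1cc(OC)cc(C[C@H]2C(=O)CCC[C@@H]2C)c1OC`  
F7 | step 6 | {[(3S)-2-[(2,5-dimethoxy-3-methylphenyl)methyl]-3-methylcyclohex-1-en-1-yl]oxy}trimethylsilane | `Cc1cc(OC)cc(CC2=C(O[Si](C)(C)C)CCC[C@@H]2C)c1OC`  
F8 | step 10 | (5S,6S)-6-[(2,5-dimethoxy-3-methylphenyl)methyl]-2,5,6-trimethylcyclohex-1-en-1-yl trifluoromethanesulfonate | `Cc1cc(OC)cc(C[C@]2(C)C(OS(=O)(=O)C(F)(F)F)=C(C)CC[C@@H]2C)c1OC`  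
F9 | step 10 | 2,5-dimethoxy-3-methyl-1-{[(1S,6S)-1,3,6-trimethylcyclohex-2-en-1-yl]methyl}benzene | `Cc1cc(OC)cc(C[C@]2(C)C=C(C)CC[C@@H]2C)c1OC`  
F10 | step 19 | tert-butyl (4aR,5S,6S,8aR)-5-[(2,5-dimethoxy-3-methylphenyl)methyl]-5,6,8a-trimethyl-2-(prop-2-en-1-yloxy)-3,4,4a,5,6,7,8,8a-octahydronaphthalene-1-carboxylate | `Cc1cc(OC)cc(C[C@]2(C)[C@H]3CCC(OCC=C)=C(C(=O)OC(C)(C)C)[C@]3(C)CC[C@@H]2C)c1OC`  
F11 | step 19 | tert-butyl (4aR,5S,6S,8aR)-5-[(2,5-dimethoxy-3-methylphenyl)methyl]-5,6,8a-trimethyl-2-oxo-1-(prop-2-en-1-yl)decahydronaphthalene-1-carboxylate (allyl group on the β face expected) | `Cc1cc(OC)cc(C[C@]2(C)[C@H]3CCC(=O)[C@@](CC=C)(C(=O)OC(C)(C)C)[C@]3(C)CC[C@@H]2C)c1OC`  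
F12 | step 19 | tert-butyl (4aR,5S,6S,8aR)-5-[(2,5-dimethoxy-3-methylphenyl)methyl]-1-(3-hydroxypropyl)-5,6,8a-trimethyl-2-oxodecahydronaphthalene-1-carboxylate | `Cc1cc(OC)cc(C[C@]2(C)[C@H]3CCC(=O)[C@@](CCCO)(C(=O)OC(C)(C)C)[C@]3(C)CC[C@@H]2C)c1OC`  
F13 | step 19 | 3-[(4aR,5S,6S,8aR)-1-(tert-butoxycarbonyl)-5-[(2,5-dimethoxy-3-methylphenyl)methyl]-5,6,8a-trimethyl-2-oxodecahydronaphthalen-1-yl]propanoic acid | `Cc1cc(OC)cc(C[C@]2(C)[C@H]3CCC(=O)[C@@](CCC(=O)O)(C(=O)OC(C)(C)C)[C@]3(C)CC[C@@H]2C)c1OC`  
F14 | step 21 | 3-[(1S,4aR,5S,6S,8aR)-5,6,8a-trimethyl-5-[(5-methyl-3,6-dioxocyclohexa-1,4-dien-1-yl)methyl]-2-oxodecahydronaphthalen-1-yl]propanoic acid | `CC1=CC(=O)C=C(C[C@]2(C)[C@H]3CCC(=O)[C@@H](CCC(=O)O)[C@]3(C)CC[C@@H]2C)C1=O`  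
A1 | alternative 1 | methyl (5E,7E)-5-methyl-4-{2-[(3E)-4-methyl-5-oxopent-3-en-1-yl]-1,3-dioxolan-2-yl}nona-5,7-dienoate (C4 as drawn) | `O=C/C(C)=C/CCC1(OCCO1)[C@@H](CCC(=O)OC)/C(C)=C/C=C/C`  
A2 | alternative 1 | trans-fused octalin C11 aldehyde with C3 dioxolane, C6=C7 alkene and C4 methyl propanoate arm | `O=C[C@]2(C)[C@H]3CCC4(OCCO4)[C@@H](CCC(=O)OC)[C@]3(C)C=C[C@@H]2C`  
A3 | alternative 2 | 6-{2-[2-ethenyl-6-[(2,5-dimethoxy-3-methylphenyl)methyl]-2,5,6-trimethylcyclohexyl]ethyl}-2,2-dimethyl-4H-1,3-dioxin-4-one (ring B configured as in 36) | `Cc1cc(OC)cc(C[C@]2(C)[C@@H](CCC3=CC(=O)OC(C)(C)O3)[C@](C)(C=C)CC[C@@H]2C)c1OC`  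
A4 | alternative 2 | cyclobutane photoadduct with ring A closed and the dioxanone retained | `Cc1cc(OC)cc(C[C@]2(C)[C@H]3CC[C@@]45OC(C)(C)OC(=O)[C@@H]4C[C@H]5[C@]3(C)CC[C@@H]2C)c1OC`  
A5 | alternative 3 | methyl (4Z,8E,12E)-5-[(tert-butyldimethylsilyl)oxy]-14-(2,5-dimethoxy-3-methylphenyl)-9,13-dimethyl-11-oxotetradeca-4,8,12-trienoate | `Cc1cc(OC)cc(C/C(C)=C/C(=O)C/C(C)=C/CC/C(O[Si](C)(C)C(C)(C)C)=C/CCC(=O)OC)c1OC`  
A6 | alternative 3 | trans-decalin C3 ketone with C7 tert-butyldimethylsilyl enol ether and no C8 methyl | `Cc1cc(OC)cc(C[C@]2(C)[C@H]3CCC(=O)[C@@H](CCC(=O)OC)[C@]3(C)CC(O[Si](C)(C)C(C)(C)C)=C2)c1OC`  
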